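**Retrosynthetic overview**
1. The labile C3 lactol is unveiled last, by neutral photolysis of a configurationally stable mixed acetal with 1-(2-nitrophenyl)ethanol.
2. The benzylic C–O bond comes from a Mitsunobu esterification of rhizonic acid (made from atraric acid) with a salicyl alcohol. The CH2OH of that alcohol comes from boronate-directed ortho-hydroxymethylation.
3. The acetal comes from the free lactol, with crystallisation-driven control of C3. The lactol comes from chelation-controlled 7-O-demethylation and dithiane unmasking.
4. Key disconnection: 3,5-dimethoxybenzyne + 1,3-dithian-2-yl anion (formyl anion equivalent) + CO2. This makes C3–C3a and C7a–C1 in one flask.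
5. Ring order: both benzene rings are bought. The only ring formed is the lactone/lactol ring, on unmasking of the aldehyde.

Assumption: C3 is a pseudo-acid lactol carbon that racemises by ring–chain tautomerism as soon as base, protic acid or water is present, so it is carried as a stable acetal, released only in the last step under neutral aprotic cold conditions, and the product is kept cold as a solid.

Atom labels follow phthalide numbering: C1 lactone C=O, C3 lactol carbon, C3a/C7a ring fusion, C5 OMe, C6 CH2O, C7 OH.

**Step 1**
Reactants: 1 1-fluoro-3,5-dimethoxybenzene; 2 1,3-dithiane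
Product: 8 2-(1,3-dithian-2-yl)-4,6-dimethoxybenzoic acid, via 2-lithio-1,3-dithiane 3 (not isolated), via (1,3-dithian-2-yl)magnesium chloride 4 (not isolated), via (2-fluoro-4,6-dimethoxyphenyl)lithium 5 (not isolated), via 3,5-dimethoxybenzyne 6 (not isolated), via arylmagnesium chloride 7 (not isolated)
Conditions: flask A: 2 (2.5 equiv), n-BuLi, THF, −30 °C, then MgCl2, 0 °C; flask B: 1, n-BuLi (1.05 equiv), THF, −78 °C, 1 h; A into B, −78 °C → rt, 3 h; CO2 (g), 0 °C; 1 M HCl
Reagents that add atoms: carbon dioxide, O=C=O; n-butyllithium, [Li]CCCC, and MgCl2, Cl[Mg]Cl (their atoms stay only in 3, 4, 5 and 7)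
Why: Proposed new method: n-BuLi lithiates 1 between F and OMe, loss of LiF on warming gives aryne 6, and the Corey–Seebach formyl anion equivalent 4 adds to the aryne carbon remote from the flanking OMe (the charge then builds up next to the inductively stabilising OMe), so two carbons that are both electrophilic by nature (the future CHO carbon C3 and ring carbon C3a, meta to both oxygens) are joined, while aryl Grignard 7 is too slow a base to take the acidic dithiane C–H and is carboxylated at C7a instead; the closest known reaction type is the aryne/Grignard/CO2 multicomponent coupling run on this same 3,5-dimethoxybenzyne with allylic Grignard reagents.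

**Step 2**
Reactants: 8 2-(1,3-dithian-2-yl)-4,6-dimethoxybenzoic acid
Product: 9 3-hydroxy-5,7-dimethoxyisobenzofuran-1(3H)-one (racemic lactol)
Conditions: PhI(OCOCF3)2 (1.5 equiv), MeCN–H2O 9:1, 0 °C → rt, 30 min
Reagents that add atoms: water, O
Why: Oxidative dethioacetalisation with a hypervalent iodine reagent frees the aldehyde, which closes at once on the ortho CO2H (ring–chain tautomerism) to form the lactone ring, C3 being a freely equilibrating racemate at this stage.

**Step 3**
Reactants: 9 3-hydroxy-5,7-dimethoxyisobenzofuran-1(3H)-one
Product: 10 3,7-dihydroxy-5-methoxyisobenzofuran-1(3H)-one (racemic lactol)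
Conditions: BCl3 (3 equiv), CH2Cl2, −78 → 0 °C; then H2O–THF, 0 °C
Reagents that add atoms: none
Why: In this chelation-controlled Lewis acid ether cleavage BCl3 binds between the lactone C=O and the neighbouring 7-OMe, so only that methyl is lost as MeCl and the 5-OMe, which has no carbonyl partner, stays.

**Step 4**
Reactants: 10 3,7-dihydroxy-5-methoxyisobenzofuran-1(3H)-one; 11 1-(2-nitrophenyl)ethanol (enantiomer chosen for (3R)-13)
Product: 13 (3R)-7-hydroxy-5-methoxy-3-[1-(2-nitrophenyl)ethoxy]isobenzofuran-1(3H)-one, via (3S)-epimer 12 (not isolated)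
Conditions: 11 (1.1 equiv), TsOH·H2O (5 mol %), toluene, 4 Å MS, 55 °C, dark; then heptane added slowly, seeds of 13, 40 → 20 °C
Reagents that add atoms: none
Why: Acid-catalysed pseudo-ester (mixed acetal) formation gives epimers 12 and 13, which interconvert through the ring-opened alkoxycarbenium ion, and seeded crystallisation drains the mixture into the less soluble 13 (crystallisation-induced diastereomer transformation, as known for menthyloxybutenolides), which sets C3 as R under control of the carbinol centre of 11.

**Step 5**
Reactants: 13 (3R)-7-hydroxy-5-methoxy-3-[1-(2-nitrophenyl)ethoxy]isobenzofuran-1(3H)-one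
Product: 15 (3R)-7-hydroxy-6-(hydroxymethyl)-5-methoxy-3-[1-(2-nitrophenyl)ethoxy]isobenzofuran-1(3H)-one, via cyclic phenylboronate 14 (not isolated)
Conditions: PhB(OH)2 (1.2 equiv), (CH2O)n (5 equiv), EtCO2H (10 mol %), toluene, reflux, Dean–Stark, dark; then propane-1,3-diol (3 equiv), THF, rt
Reagents that add atoms: paraformaldehyde (reacts as formaldehyde), C=O; phenylboronic acid, OB(O)c1ccccc1 (its atoms stay only in 14)
Why: In this Nagata-type boronate-templated ortho-hydroxymethylation the aryl boronate delivers formaldehyde only to the free ortho carbon C6 (C7a is blocked, C4 is out of reach), diol exchange frees the salicyl alcohol, and any C3 epimer caused by the weak acid is a diastereomer that is removed on crystallisation.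

**Step 6**
Reactants: 16 methyl 2,4-dihydroxy-3,6-dimethylbenzoate (atraric acid)
Product: 17 methyl 2-hydroxy-4-methoxy-3,6-dimethylbenzoate
Conditions: MeI (1.1 equiv), K2CO3 (1.05 equiv), acetone, reflux
Reagents that add atoms: iodomethane, CI
Why: This Williamson ether synthesis is selective because the 2-OH is locked in a hydrogen bond to the ester C=O, so only the 4-OH is deprotonated and methylated.

**Step 7**
Reactants: 17 methyl 2-hydroxy-4-methoxy-3,6-dimethylbenzoate
Product: 18 2-hydroxy-4-methoxy-3,6-dimethylbenzoic acid (rhizonic acid)
Conditions: KOH (6 equiv), DMSO–H2O 4:1, 90 °C; then 2 M HCl, 0 °C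
Reagents that add atoms: potassium hydroxide, [K+].[OH-]
Why: Saponification of the hindered ester is forced by poorly solvated hydroxide in DMSO, and cold acidification avoids decarboxylation of the electron-rich salicylic acid.

**Step 8**
Reactants: 15 (3R)-7-hydroxy-6-(hydroxymethyl)-5-methoxy-3-[1-(2-nitrophenyl)ethoxy]isobenzofuran-1(3H)-one; 18 rhizonic acid (1.2 equiv)
Product: 19 {(1R)-4-hydroxy-6-methoxy-1-[1-(2-nitrophenyl)ethoxy]-3-oxo-1,3-dihydroisobenzofuran-5-yl}methyl 2-hydroxy-4-methoxy-3,6-dimethylbenzoate
Conditions: PPh3 (1.3 equiv), DIAD (1.3 equiv), THF, 0 °C → rt, dark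
Reagents that add atoms: none
Why: In this Mitsunobu esterification the primary benzylic OH is activated as its oxyphosphonium salt (or collapses to the ortho-quinone methide) and is attacked by the carboxylate oxygen of 18, so the shielding of the acid carbonyl does not matter, the far more acidic CO2H outcompetes the hydrogen-bonded phenols, and neither stereocentre is touched.

**Step 9**
Reactants: 19 the acetal-protected benzyl ester
Product: 20 CNP0398000.1, [(1R)-1,4-dihydroxy-6-methoxy-3-oxo-1,3-dihydroisobenzofuran-5-yl]methyl 2-hydroxy-4-methoxy-3,6-dimethylbenzoate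
Conditions: hν (365 nm LED), dry MeCN (5 mM), −20 °C, N2; evaporate below 0 °C, triturate with cold Et2O–pentane
Reagents that add atoms: none
Why: Norrish-type intramolecular redox photolysis of the 1-(2-nitrophenyl)ethyl ether (H-abstraction by the excited nitro group, aci-nitro cyclisation, hemiketal collapse) breaks only the O–CH(CH3)Ar bond, so the C3–O bond and the R configuration are retained, and no acid, base or water that would open the lactol is present.

**Compound list**
1 | 1-fluoro-3,5-dimethoxybenzene | COc1cc(F)cc(OC)c1 | starting material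
2 | 1,3-dithiane | C1CSCSC1 | starting material
3 | 2-lithio-1,3-dithiane | [Li]C1SCCCS1 | intermediate
4 | (1,3-dithian-2-yl)magnesium chloride | Cl[Mg]C1SCCCS1 | intermediate
5 | (2-fluoro-4,6-dimethoxyphenyl)lithium | [Li]c1c(F)cc(OC)cc1OC | intermediate
6 | 3,5-dimethoxybenzyne | C1#CC(OC)=CC(OC)=C1 | intermediate
7 | [2-(1,3-dithian-2-yl)-4,6-dimethoxyphenyl]magnesium chloride | COc1cc(OC)c([Mg]Cl)c(C2SCCCS2)c1 | intermediate
8 | 2-(1,3-dithian-2-yl)-4,6-dimethoxybenzoic acid | COc1cc(OC)c(C(=O)O)c(C2SCCCS2)c1 | intermediate
9 | 3-hydroxy-5,7-dimethoxyisobenzofuran-1(3H)-one (racemic) | COc1cc(OC)c2c(c1)C(O)OC2=O | intermediate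
10 | 3,7-dihydroxy-5-methoxyisobenzofuran-1(3H)-one (racemic) | COc1cc(O)c2c(c1)C(O)OC2=O | intermediate
11 | 1-(2-nitrophenyl)ethanol (one enantiomer; carbinol stereocentre left unspecified in the SMILES of 11–15 and 19) | CC(O)c1ccccc1[N+](=O)[O-] | starting material
12 | (3S)-7-hydroxy-5-methoxy-3-[1-(2-nitrophenyl)ethoxy]isobenzofuran-1(3H)-one | COc1cc2c(c(O)c1)C(=O)O[C@@H]2OC(C)c1ccccc1[N+](=O)[O-] | intermediate
13 | (3R)-7-hydroxy-5-methoxy-3-[1-(2-nitrophenyl)ethoxy]isobenzofuran-1(3H)-one | COc1cc2c(c(O)c1)C(=O)O[C@H]2OC(C)c1ccccc1[N+](=O)[O-] | intermediate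
14 | cyclic phenylboronate of 15 (B bridges the 7-O and the new 6-CH2O; 3R) | COc1cc2c(c3OB(c4ccccc4)OCc13)C(=O)O[C@H]2OC(C)c1ccccc1[N+](=O)[O-] | intermediate
15 | (3R)-7-hydroxy-6-(hydroxymethyl)-5-methoxy-3-[1-(2-nitrophenyl)ethoxy]isobenzofuran-1(3H)-one | OCc1c(OC)cc2c(c1O)C(=O)O[C@H]2OC(C)c1ccccc1[N+](=O)[O-] | intermediate
16 | methyl 2,4-dihydroxy-3,6-dimethylbenzoate (atraric acid) | COC(=O)c1c(C)cc(O)c(C)c1O | starting material
17 | methyl 2-hydroxy-4-methoxy-3,6-dimethylbenzoate | COC(=O)c1c(C)cc(OC)c(C)c1O | intermediate
18 | 2-hydroxy-4-methoxy-3,6-dimethylbenzoic acid (rhizonic acid) | OC(=O)c1c(C)cc(OC)c(C)c1O | intermediate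
19 | acetal-protected benzyl ester (C3 R) | COc1cc(C)c(C(=O)OCc2c(OC)cc3c(c2O)C(=O)O[C@H]3OC(C)c2ccccc2[N+](=O)[O-])c(O)c1C | intermediate
20 | CNP0398000.1 (C3 R) | COc1cc(C)c(C(=O)OCc2c(OC)cc3c(c2O)C(=O)O[C@H]3O)c(O)c1C | target

**Step count**
Total steps: 9. Longest linear sequence: 7 (steps 1, 2, 3, 4, 5, 8, 9).

**The three steps most likely to fail**

Risk one is step 1. The aryne relay can lose material in three ways: attack of 5 on 6 to give a biaryl, proton shuffling between 7 and the dithiane C–H, and lithiation of 1 between the two OMe groups. The fallback splits the relay into carboxylation first and an addition–elimination second. It sets out from 1, which with n-BuLi at −78 °C and CO2 without warming gives 2-fluoro-4,6-dimethoxybenzoic acid F1. The lithium carboxylate of F1 then guides 2-lithio-1,3-dithiane 3 (3 equiv, THF, −78 → 0 °C) to displace the ortho fluoride by carboxylate-assisted SNAr. Both OMe groups are meta to the C–F carbon and so do not deactivate it. Acid work-up comes back to the route at 8.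

Risk two is step 4. Which epimer crystallises with a given enantiomer of 11 cannot be predicted. Long exposure to acid also invites irreversible C-arylation of the cation by a second electron-rich ring. The fallback replaces thermodynamic control by kinetic control and sets out from 10. SOCl2 (cat. DMF, CH2Cl2, 0 °C) gives the pseudo-chloride 3-chloro-7-hydroxy-5-methoxyisobenzofuran-1(3H)-one F2, whose enantiomers interconvert by chloride exchange (Bu4NCl, 10 mol %). Substitution by 11 (enantiomer as required for the 3R acetal) follows at −40 °C in the presence of 1-[3,5-bis(trifluoromethyl)phenyl]-3-[trans-2-(dimethylamino)cyclohexyl]thiourea (10 mol %) and 2,6-lutidine. This is a dynamic kinetic resolution with double stereodifferentiation, and the catalyst enantiomer is matched to 11 by experiment. It comes back to the route at 13.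

Risk three is step 9. The bond cleavage is reliable. However, the freed lactol can racemise during concentration, and short-wavelength light could ionise the ortho-hydroxybenzyl ester. The fallback accepts racemisation and sets C3 again on the finished skeleton. It sets out from 19, which is photolysed at rt to the configurationally equilibrating lactol F3. An (R)-selective lipase (Candida antarctica lipase B, immobilised, or one found by screening) with vinyl acetate in dry MTBE, without added base, converts F3 by enzymatic acylative dynamic kinetic resolution. The product is the storable (3R)-3-acetoxy derivative F4. The same lipase with n-BuOH in dry MTBE at 0 °C removes the acetyl group by O–acyl cleavage just before use. This comes back to the route at 20.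

**Further compounds**
F1 | step 1 | 2-fluoro-4,6-dimethoxybenzoic acid | COc1cc(F)c(C(=O)O)c(OC)c1
F2 | step 4 | 3-chloro-7-hydroxy-5-methoxyisobenzofuran-1(3H)-one (racemic) | COc1cc(O)c2c(c1)C(Cl)OC2=O
F3 | step 9 | lactol of 20 with equilibrating C3 (racemic) | COc1cc(C)c(C(=O)OCc2c(OC)cc3c(c2O)C(=O)OC3O)c(O)c1C
F4 | step 9 | (3R)-3-acetoxy derivative of 20 | COc1cc(C)c(C(=O)OCc2c(OC)cc3c(c2O)C(=O)O[C@H]3OC(C)=O)c(O)c1C
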